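## Retrosynthetic overview

1. Target ⇐ Morita–Baylis–Hillman hydroxymethylation (C2–CH2OH) of the 4-angeloyloxy-6-tigloyloxy-5-isopropyl enone ⇐ angeloylation of the C4 alcohol and hydrolysis of a C1 dimethyl ketal.
2. Key disconnection C5–iPr: semipinacol 1,2-shift of isopropyl from C4 to C5 of a syn epoxy tertiary alcohol, merged with an Evans–Tishchenko hydride transfer from tiglaldehyde that sets C4–OH and leaves C6–O as the tiglate.
3. Epoxy alcohol ⇐ desymmetrising hydroxyl-directed asymmetric epoxidation of achiral 1-isopropyl-4,4-dimethoxycyclohexa-2,5-dienol ⇐ isopropylmagnesium chloride + p-benzoquinone mono(dimethyl ketal).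
4. Rings: the six-membered carbocycle is bought and never opened; the only ring formed is the oxirane (step 2), which is opened again in the key step (step 3).

## Assumptions and conventions

- Assumption: the first compound is bought as p-benzoquinone protected at one carbonyl as its dimethyl ketal; the ketal is carried as a protecting group and removed in step 5.
- Assumption: the ligand antipode in step 2 is the one that gives the (1S,2R,6R) epoxy alcohol; if the sense of induction is the reverse, the other antipode is used.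
- Locants C1–C6 in the comments are those of the target enone (C1 carbonyl, C2 bearing CH2OH, C4 angelate, C5 isopropyl, C6 tiglate).

## Route

Step 1
Reactants: 1 4,4-dimethoxycyclohexa-2,5-dien-1-one; 2 isopropylmagnesium chloride
Product: 3 4,4-dimethoxy-1-(propan-2-yl)cyclohexa-2,5-dien-1-ol
Conditions: iPrMgCl (1.3 equiv), LaCl3·2LiCl (30 mol %), THF, −78 → −20 °C; then H2O (pH 7 buffer)
Reagents that add atoms: none
Why: 1,2-Addition of a Grignard reagent to the cross-conjugated carbonyl of a quinone monoketal (LaCl3·2LiCl suppresses reduction and enolisation by the secondary alkyl reagent) gives the achiral tertiary bis-allylic alcohol, so no stereocentre is made here.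

Step 2
Reactants: 3 4,4-dimethoxy-1-(propan-2-yl)cyclohexa-2,5-dien-1-ol
Product: 4 (1S,2R,6R)-5,5-dimethoxy-2-(propan-2-yl)-7-oxabicyclo[4.1.0]hept-3-en-2-ol
Conditions: Hf(OtBu)4 (10 mol %), (1R,2R)-cyclohexane-1,2-diamine-derived bishydroxamic acid ligand (12 mol %), cumene hydroperoxide (1.1 equiv), MgO, toluene, 0 °C
Reagents that add atoms: cumene hydroperoxide (CC(C)(OO)c1ccccc1)
Why: Hydroxyl-directed asymmetric epoxidation of a tertiary allylic alcohol with a tetravalent hafnium bishydroxamate catalyst, run as a desymmetrisation: the hafnium-bound alkoxide delivers the peroxide oxygen to its own face (oxirane syn to OH) and the ligand chooses one of the two enantiotopic alkenes, which fixes C4, C5 and C6 at once, while any second epoxidation consumes mainly the minor enantiomer.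

Step 3
Reactants: 4 (1S,2R,6R)-5,5-dimethoxy-2-(propan-2-yl)-7-oxabicyclo[4.1.0]hept-3-en-2-ol; 5 (2E)-2-methylbut-2-enal (tiglaldehyde)
Product: 8 (1R,5S,6S)-5-hydroxy-2,2-dimethoxy-6-(propan-2-yl)cyclohex-3-en-1-yl (2E)-2-methylbut-2-enoate, via rearranged hydroxy enone 6 (not isolated), via samarium hemiacetal 7 (not isolated)
Conditions: SmI2 (30 mol %, premixed with 5), 5 (4 equiv), ClCH2CH2Cl/THF, −10 °C → rt
Reagents that add atoms: none
Why: Proposed new method: a samarium-catalysed tandem semipinacol rearrangement/Evans–Tishchenko reduction in which an α,β-unsaturated aldehyde is the hydride donor and acyl source; the trivalent samarium alkoxide formed from SmI2 and the aldehyde opens the oxirane of 4 at C5 while the isopropyl group, antiperiplanar to the breaking C5–O bond because it is trans to the oxirane, shifts from C4 to C5 with inversion at C5 to give keto alkoxide 6 (iPr trans to C6–O), the C6 alkoxide adds to tiglaldehyde to give hemiacetal 7, and hydride transfer within a six-membered samarium chelate reduces the new C4 ketone from the face of the C6 oxygen, which gives the 1,3-anti alcohol (C4–OH cis to iPr) and leaves the oxidised hemiacetal as the C6 tiglate; the closest known reactions are the samarium-promoted tandem semipinacol/Tishchenko reaction of tertiary 2,3-epoxy alcohols with saturated or aromatic aldehydes and the Evans–Tishchenko anti-reduction of β-hydroxy ketones, neither shown with a migrating isopropyl group next to a ketal or with an enal as the aldehyde.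

Step 4
Reactants: 8 (1R,5S,6S)-5-hydroxy-2,2-dimethoxy-6-(propan-2-yl)cyclohex-3-en-1-yl (2E)-2-methylbut-2-enoate; 9 (2Z)-2-methylbut-2-enoic acid (angelic acid)
Product: 11 (1R,5S,6S)-2,2-dimethoxy-5-{[(2Z)-2-methylbut-2-enoyl]oxy}-6-(propan-2-yl)cyclohex-3-en-1-yl (2E)-2-methylbut-2-enoate, via mixed anhydride 10 (not isolated)
Conditions: 9, 2,4,6-trichlorobenzoyl chloride, Et3N, toluene, rt; then 8, toluene, 75 °C (no DMAP)
Reagents that add atoms: none
Why: Yamaguchi esterification through mixed anhydride 10 run without DMAP, the usual way to angeloylate a hindered secondary alcohol without Z to E isomerisation, acylates the only free hydroxyl with retention at C4.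

Step 5
Reactants: 11 (1R,5S,6S)-2,2-dimethoxy-5-{[(2Z)-2-methylbut-2-enoyl]oxy}-6-(propan-2-yl)cyclohex-3-en-1-yl (2E)-2-methylbut-2-enoate
Product: 12 (4S,5S,6R)-4-{[(2Z)-2-methylbut-2-enoyl]oxy}-6-{[(2E)-2-methylbut-2-enoyl]oxy}-5-(propan-2-yl)cyclohex-2-en-1-one
Conditions: TsOH·H2O (10 mol %), acetone/H2O (9:1), rt
Reagents that add atoms: water (O)
Why: Acid-catalysed hydrolysis of the allylic dimethyl ketal, far faster than cleavage of the two hindered conjugated esters, frees the C1 ketone in conjugation with C2=C3 without touching a stereocentre.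

Step 6
Reactants: 12 (4S,5S,6R)-4-{[(2Z)-2-methylbut-2-enoyl]oxy}-6-{[(2E)-2-methylbut-2-enoyl]oxy}-5-(propan-2-yl)cyclohex-2-en-1-one; 13 formaldehyde
Product: 14 (4S,5S,6R)-2-(hydroxymethyl)-4-{[(2Z)-2-methylbut-2-enoyl]oxy}-6-{[(2E)-2-methylbut-2-enoyl]oxy}-5-(propan-2-yl)cyclohex-2-en-1-one
Conditions: 37 % aq. CH2O, imidazole (1 equiv), THF/1 M aq. NaHCO3 (1:1), rt
Reagents that add atoms: none
Why: Morita–Baylis–Hillman reaction: imidazole adds to C3, the enolate adds to formaldehyde at C2 and imidazole is expelled, so CH2OH can only end on the α-carbon, and the nearly neutral medium leaves both esters and C4–C6 unchanged.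

## Compound list

1 | 4,4-dimethoxycyclohexa-2,5-dien-1-one (p-benzoquinone mono(dimethyl ketal)) | COC1(OC)C=CC(=O)C=C1 | starting material
2 | isopropylmagnesium chloride | CC(C)[Mg]Cl | starting material
3 | 4,4-dimethoxy-1-(propan-2-yl)cyclohexa-2,5-dien-1-ol (achiral) | CC(C)C1(O)C=CC(OC)(OC)C=C1 | intermediate
4 | (1S,2R,6R)-5,5-dimethoxy-2-(propan-2-yl)-7-oxabicyclo[4.1.0]hept-3-en-2-ol (oxirane cis to OH, isopropyl trans to the oxirane) | CC(C)[C@@]1(O)C=CC(OC)(OC)[C@@H]2O[C@H]12 | intermediate
5 | (2E)-2-methylbut-2-enal (tiglaldehyde) | C/C=C(\C)C=O | starting material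
6 | (5R,6R)-5-hydroxy-4,4-dimethoxy-6-(propan-2-yl)cyclohex-2-en-1-one (present as its samarium alkoxide; OH and isopropyl trans) | O=C1C=CC(OC)(OC)[C@H](O)[C@H]1C(C)C | intermediate
7 | (5R,6R)-5-{[(2E)-1-hydroxy-2-methylbut-2-en-1-yl]oxy}-4,4-dimethoxy-6-(propan-2-yl)cyclohex-2-en-1-one (samarium-bound hemiacetal; hemiacetal carbon not controlled) | O=C1C=CC(OC)(OC)[C@H](OC(O)/C(C)=C/C)[C@H]1C(C)C | intermediate
8 | (1R,5S,6S)-5-hydroxy-2,2-dimethoxy-6-(propan-2-yl)cyclohex-3-en-1-yl (2E)-2-methylbut-2-enoate | O[C@H]1C=CC(OC)(OC)[C@H](OC(=O)/C(C)=C/C)[C@H]1C(C)C | intermediate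
9 | (2Z)-2-methylbut-2-enoic acid (angelic acid) | C/C=C(/C)C(=O)O | starting material
10 | (2Z)-2-methylbut-2-enoic 2,4,6-trichlorobenzoic anhydride | C/C=C(/C)C(=O)OC(=O)c1c(Cl)cc(Cl)cc1Cl | intermediate
11 | (1R,5S,6S)-2,2-dimethoxy-5-{[(2Z)-2-methylbut-2-enoyl]oxy}-6-(propan-2-yl)cyclohex-3-en-1-yl (2E)-2-methylbut-2-enoate | C/C=C(/C)C(=O)O[C@H]1C=CC(OC)(OC)[C@H](OC(=O)/C(C)=C/C)[C@H]1C(C)C | intermediate
12 | (4S,5S,6R)-4-{[(2Z)-2-methylbut-2-enoyl]oxy}-6-{[(2E)-2-methylbut-2-enoyl]oxy}-5-(propan-2-yl)cyclohex-2-en-1-one | C/C=C(/C)C(=O)O[C@H]1C=CC(=O)[C@H](OC(=O)/C(C)=C/C)[C@H]1C(C)C | intermediate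
13 | formaldehyde | C=O | starting material
14 | (4S,5S,6R)-2-(hydroxymethyl)-4-{[(2Z)-2-methylbut-2-enoyl]oxy}-6-{[(2E)-2-methylbut-2-enoyl]oxy}-5-(propan-2-yl)cyclohex-2-en-1-one | C/C=C(/C)C(=O)O[C@H]1C=C(CO)C(=O)[C@H](OC(=O)/C(C)=C/C)[C@H]1C(C)C | target

## Step count and risk

Total step count: 6. Longest linear sequence: 6 steps (1 → 3 → 4 → 8 → 11 → 12 → 14).

**Step 3 (the proposed new step).**
- Risks: migration of the ring alkenyl carbon instead of isopropyl (ring contraction), retro-aldol opening of 6 before the hydride transfer, conjugate addition to the enal, and ionisation of the ketal.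
- Fallback (known chemistry, stepwise, with borohydride as hydride source and both esters made by acylation): it sets out from 4 and comes back at 11.
- ZnBr2 in CH2Cl2 at 0 °C carries out the Lewis-acid semipinacol rearrangement alone, and hydroxy enone 6 is isolated.
- Me4NBH(OAc)3 in MeCN/AcOH at −30 °C reduces the ketone by hydride delivery from the C6 hydroxyl to give the 1,3-anti diol (1R,2S,3S)-6,6-dimethoxy-2-(propan-2-yl)cyclohex-4-ene-1,3-diol F1.
- The less hindered allylic hydroxyl is acylated first with mixed anhydride 10 (toluene, 75 °C) to give (1S,5R,6R)-5-hydroxy-4,4-dimethoxy-6-(propan-2-yl)cyclohex-2-en-1-yl (2Z)-2-methylbut-2-enoate F2.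
- (2E)-2-Methylbut-2-enoyl chloride with pyridine and DMAP in CH2Cl2 then esterifies the remaining hindered hydroxyl, which gives 11.

**Step 2.**
- Risks: low enantioselectivity on this cyclic cis-alkene, and acid-promoted ionisation of the tertiary bis-allylic alcohol or the ketal.
- Fallback (order of events reversed, absolute configuration set by nucleophilic epoxidation): it sets out from 1 and comes back at 4.
- Weitz–Scheffer epoxidation of 1 under chiral phase transfer (tBuOOH, aq. NaOH, N-benzylcinchonidinium chloride or its cinchoninium pseudo-enantiomer, toluene, 0 °C; enrichment by crystallisation) gives (1S,6R)-5,5-dimethoxy-7-oxabicyclo[4.1.0]hept-3-en-2-one F3.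
- Addition of 2 (LaCl3·2LiCl, THF, −78 °C) to the ketone from the face opposite the oxirane places OH cis and isopropyl trans to the oxirane, which is 4.

**Step 6.**
- Risks: slow addition of imidazole next to the axial C4 ester, and loss or migration of the α-acyloxy ester in the aqueous base.
- Fallback (C2–C bond made by cross-coupling instead of an aldol step): it sets out from 12 and comes back at 14.
- α-Iodination with I2 and pyridine in CH2Cl2 gives (4R,5S,6R)-2-iodo-4-{[(2Z)-2-methylbut-2-enoyl]oxy}-6-{[(2E)-2-methylbut-2-enoyl]oxy}-5-(propan-2-yl)cyclohex-2-en-1-one F4.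
- Stille coupling with Bu3SnCH2OH (Pd(PPh3)4, a zerovalent palladium catalyst, CuI, dioxane, 80 °C) gives 14.

## Further compounds

F1 | step 3 | (1R,2S,3S)-6,6-dimethoxy-2-(propan-2-yl)cyclohex-4-ene-1,3-diol | O[C@H]1C=CC(OC)(OC)[C@H](O)[C@H]1C(C)C
F2 | step 3 | (1S,5R,6R)-5-hydroxy-4,4-dimethoxy-6-(propan-2-yl)cyclohex-2-en-1-yl (2Z)-2-methylbut-2-enoate | C/C=C(/C)C(=O)O[C@H]1C=CC(OC)(OC)[C@H](O)[C@H]1C(C)C
F3 | step 2 | (1S,6R)-5,5-dimethoxy-7-oxabicyclo[4.1.0]hept-3-en-2-one | O=C1C=CC(OC)(OC)[C@@H]2O[C@H]12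
F4 | step 6 | (4R,5S,6R)-2-iodo-4-{[(2Z)-2-methylbut-2-enoyl]oxy}-6-{[(2E)-2-methylbut-2-enoyl]oxy}-5-(propan-2-yl)cyclohex-2-en-1-one | C/C=C(/C)C(=O)O[C@H]1C=C(I)C(=O)[C@H](OC(=O)/C(C)=C/C)[C@H]1C(C)C
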